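The target is cut at the two pyranone ether bonds O1–C2 and O1''–C2'' (rings C and C''). C2 and C2'' are benzylic carbons para to the oxygens of the two B rings (4'-OMe and 4'''-OH). One DDQ treatment of an open-chain (2S,3S)-2,3-dibenzyl-1,4-diaryl-1,4-butanedione should therefore turn both CH2 groups into quinone-methide-type electrophiles. The ortho-hydroxyls of rings A and A'' capture them, closing both rings and setting C2 and C2'' trans to the preset C3 and C3''. The precursor comes from a trans-dibenzylbutyrolactone (Stobbe condensation, asymmetric hydrogenation, trans-alkylation), whose derived dialdehyde takes up two phloroglucinol-derived aryllithiums.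

Key step: step 12

Assumption: flavanone numbering is used, with double primes for the half that carries the 4-hydroxyphenyl ring; the (R,R) ligand antipode in step 2 is the one expected to give (S)-4, and the mirror-image ligand would be taken if the sense proved opposite.

Step 1
Reactants: 1 dimethyl succinate; 2 4-methoxybenzaldehyde
Product: 3 (E)-3-(methoxycarbonyl)-4-(4-methoxyphenyl)but-3-enoic acid
Conditions: NaOMe (2.2 equiv), MeOH, reflux; then aq HCl
Reagents that add atoms: none
Why: Stobbe condensation, in which the succinate enolate adds to the aldehyde, lactonises and ring-opens by elimination to the (E)-arylidene half-ester, the standard outcome for aryl aldehydes.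

Step 2
Reactants: 3 (E)-3-(methoxycarbonyl)-4-(4-methoxyphenyl)but-3-enoic acid
Product: 4 (S)-3-(methoxycarbonyl)-4-(4-methoxyphenyl)butanoic acid
Conditions: H2 (5 bar), [Rh(cod)((R,R)-Et-DuPhos)]BF4 (0.5 mol %), NaOMe (0.1 equiv), MeOH, rt
Reagents that add atoms: none
Why: Rhodium–bisphosphine asymmetric hydrogenation of an itaconate-type half-ester, in which the chelating carboxylate and the chiral ligand direct H2 to one olefin face and so set the (S) centre by catalyst control.

Step 3
Reactants: 4 (S)-3-(methoxycarbonyl)-4-(4-methoxyphenyl)butanoic acid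
Product: 6 (S)-4-(4-methoxybenzyl)dihydrofuran-2(3H)-one, via hydroxy acid 5 (not isolated)
Conditions: KOH (1.0 equiv), EtOH; CaCl2, NaBH4, EtOH, −10 °C to rt; then 3 M HCl, rt
Reagents that add atoms: none
Why: Chemoselective borohydride reduction of the ester beside the unreactive carboxylate salt, followed by acid lactonisation, gives the beta-benzyl lactone without touching the stereocentre.

Step 4
Reactants: 6 (S)-4-(4-methoxybenzyl)dihydrofuran-2(3H)-one; 7 4-(benzyloxy)benzyl bromide
Product: 9 (3S,4S)-3-[4-(benzyloxy)benzyl]-4-(4-methoxybenzyl)dihydrofuran-2(3H)-one, via lithium enolate 8 (not isolated)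
Conditions: LiHMDS (1.1 equiv), THF, −78 °C; then 7, DMPU, −78 to −40 °C
Reagents that add atoms: none
Why: Lactone enolate alkylation, in which the benzyl bromide approaches the enolate face opposite the C4 benzyl group, so the new C3 centre forms trans by substrate control, as in dibenzylbutyrolactone lignan syntheses.

Step 5
Reactants: 9 (3S,4S)-3-[4-(benzyloxy)benzyl]-4-(4-methoxybenzyl)dihydrofuran-2(3H)-one
Product: 10 (2S,3S)-2-[4-(benzyloxy)benzyl]-3-(4-methoxybenzyl)butane-1,4-diol
Conditions: LiAlH4, THF, 0 °C to rt; H2O/aq NaOH work-up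
Reagents that add atoms: none
Why: Hydride reduction of the lactone to the 1,4-diol is faster than enolisation, so both stereocentres are kept.

Step 6
Reactants: 10 (2S,3S)-2-[4-(benzyloxy)benzyl]-3-(4-methoxybenzyl)butane-1,4-diol
Product: 11 (2S,3S)-2-[4-(benzyloxy)benzyl]-3-(4-methoxybenzyl)butanedial
Conditions: (COCl)2, DMSO, CH2Cl2, −78 °C; i-Pr2NEt, −78 to −30 °C; cold pH 7 buffer; used crude
Reagents that add atoms: none
Why: Swern oxidation activates both hydroxyls as alkoxysulfonium ions before base is added, so the dialdehyde forms without lactol or lactone formation, and the hindered base at low temperature limits alpha-epimerisation.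

Step 7
Reactants: 12 phloroglucinol
Product: 13 1,3,5-tris(methoxymethoxy)benzene
Conditions: MOMCl (3.6 equiv), i-Pr2NEt, CH2Cl2/DMF, 0 °C to rt
Reagents that add atoms: chloromethyl methyl ether, COCCl
Why: O-alkylation of the phenols with the hard electrophile MOMCl (acetal protection) gives the tris-ether that directs the later lithiation.

Step 8
Reactants: 11 (2S,3S)-2-[4-(benzyloxy)benzyl]-3-(4-methoxybenzyl)butanedial; 13 1,3,5-tris(methoxymethoxy)benzene
Product: 15 (2S,3S)-2-[4-(benzyloxy)benzyl]-3-(4-methoxybenzyl)-1,4-bis[2,4,6-tris(methoxymethoxy)phenyl]butane-1,4-diol (mixture of carbinol epimers), via aryllithium 14 (not isolated)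
Conditions: 13 (3.3 equiv), n-BuLi (3.0 equiv), THF, 0 °C; then 11 added slowly at −78 °C, to 0 °C; pH 7 buffer
Reagents that add atoms: none
Why: Directed ortho-lithiation between two OMOM groups and 1,2-addition of the aryllithium to both formyl groups (inverse addition keeps the nucleophile in excess); the new carbinol centres form unselectively, which is harmless because step 9 removes them.

Step 9
Reactants: 15 (2S,3S)-2-[4-(benzyloxy)benzyl]-3-(4-methoxybenzyl)-1,4-bis[2,4,6-tris(methoxymethoxy)phenyl]butane-1,4-diol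
Product: 16 (2S,3S)-2-[4-(benzyloxy)benzyl]-3-(4-methoxybenzyl)-1,4-bis[2,4,6-tris(methoxymethoxy)phenyl]butane-1,4-dione
Conditions: Dess–Martin periodinane (3 equiv), NaHCO3, CH2Cl2, 0 °C to rt
Reagents that add atoms: none
Why: Dess–Martin oxidation of the secondary benzylic alcohols under buffered, non-basic conditions gives the aryl ketones without ionising the electron-rich carbinols or epimerising the alpha centres.

Step 10
Reactants: 16 (2S,3S)-2-[4-(benzyloxy)benzyl]-3-(4-methoxybenzyl)-1,4-bis[2,4,6-tris(methoxymethoxy)phenyl]butane-1,4-dione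
Product: 17 (2S,3S)-2-[4-(benzyloxy)benzyl]-1,4-bis[2-hydroxy-4,6-bis(methoxymethoxy)phenyl]-3-(4-methoxybenzyl)butane-1,4-dione
Conditions: MgBr2·OEt2 (3 equiv), Et2O/toluene, 0 °C to rt; aq NH4Cl
Reagents that add atoms: none
Why: Chelation-controlled Lewis acid ether cleavage, in which magnesium bridges the ketone oxygen and one ortho acetal oxygen and activates only that MOM group toward bromide; the resulting magnesium phenoxide chelate then shields the second ortho and the para MOM groups.

Step 11
Reactants: 17 (2S,3S)-2-[4-(benzyloxy)benzyl]-1,4-bis[2-hydroxy-4,6-bis(methoxymethoxy)phenyl]-3-(4-methoxybenzyl)butane-1,4-dione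
Product: 18 (2S,3S)-2-(4-hydroxybenzyl)-1,4-bis[2-hydroxy-4,6-bis(methoxymethoxy)phenyl]-3-(4-methoxybenzyl)butane-1,4-dione
Conditions: H2 (1 atm), 10% Pd/C, EtOAc, rt
Reagents that add atoms: none
Why: Palladium-catalysed hydrogenolysis of the benzyl aryl ether under neutral conditions leaves the MOM acetals and the hindered, hydrogen-bonded aryl ketones untouched.

Step 12
Reactants: 18 (2S,3S)-2-(4-hydroxybenzyl)-1,4-bis[2-hydroxy-4,6-bis(methoxymethoxy)phenyl]-3-(4-methoxybenzyl)butane-1,4-dione
Product: 20 (2S,3R,2''S,3''R)-2''-(4-hydroxyphenyl)-2-(4-methoxyphenyl)-5,7,5'',7''-tetrakis(methoxymethoxy)-3,3''-biflavanone, via monoflavanone 19 (not isolated)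
Conditions: DDQ (2.2 equiv), 4 Å MS, 1,4-dioxane, rt, then 50 °C
Reagents that add atoms: none
Why: Proposed new method: DDQ should oxidise the free 4-hydroxybenzyl unit at room temperature to a para-quinone methide at C2'' and, on warming, abstract hydride from the CH2 para to the methoxy group to give the quinone-methide-type benzylic cation at C2; the ortho-hydroxyl of ring A'' and then of ring A adds to each exocyclic carbon and ring B regains aromaticity. The closest known reactions are the DDQ or Ag2O oxidation of 4-alkylphenols to para-quinone methides trapped by an internal oxygen nucleophile and the DDQ cyclisation of 2'-hydroxydihydrochalcones to flavanones, whereas a stereocontrolled double closure on an alpha,alpha'-linked bis-dihydrochalcone has no precedent. Ring C'' and ring C each close in the 6-exo-trig mode, the phenol oxygen attacking the exocyclic methide carbon. C2'' and C2 are set by substrate control from C3'' and C3: in the chair-like transition state the ring B aryl group and the bulky C3 substituent both lie pseudo-equatorial, which gives the 2,3-trans and 2'',3''-trans arrangement, also the thermodynamic one should a C2–O bond re-ionise. The step needs oxidation only at the two CH2 groups para to oxygen (the most hydridic C–H bonds, while the acyl-deactivated, hydrogen-bonded ring A phenols and the MOM acetals resist DDQ), phenol capture faster than tautomerisation of the methide to a chalcone or 5-exo capture by the remote ketone oxygen, and no overoxidation to a flavone; these are addressed by the short 6-exo tether, exact oxidant stoichiometry, dry medium and the lowest workable temperature.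

Step 13
Reactants: 20 (2S,3R,2''S,3''R)-2''-(4-hydroxyphenyl)-2-(4-methoxyphenyl)-5,7,5'',7''-tetrakis(methoxymethoxy)-3,3''-biflavanone
Product: 21 (2S,3R,2''S,3''R)-5,7,5'',7''-tetrahydroxy-2''-(4-hydroxyphenyl)-2-(4-methoxyphenyl)-3,3''-biflavanone (CNP0196568.1)
Conditions: HCl (3 M in MeOH), THF, 40 °C
Reagents that add atoms: none
Why: Acid-catalysed acetal methanolysis removes the four MOM groups, while the diequatorial trans-flavanone rings are acid-stable and the methyl ether is untouched.

Compound list
1 | dimethyl succinate | COC(=O)CCC(=O)OC | starting material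
2 | 4-methoxybenzaldehyde | COc1ccc(C=O)cc1 | starting material
3 | (E)-3-(methoxycarbonyl)-4-(4-methoxyphenyl)but-3-enoic acid | COC(=O)/C(=C/c1ccc(OC)cc1)CC(=O)O | intermediate
4 | (S)-3-(methoxycarbonyl)-4-(4-methoxyphenyl)butanoic acid | COc1ccc(C[C@@H](CC(=O)O)C(=O)OC)cc1 | intermediate
5 | (S)-4-hydroxy-3-(4-methoxybenzyl)butanoic acid (formed as its salt) | COc1ccc(C[C@@H](CC(=O)O)CO)cc1 | intermediate (not isolated)
6 | (S)-4-(4-methoxybenzyl)dihydrofuran-2(3H)-one | COc1ccc(C[C@@H]2COC(=O)C2)cc1 | intermediate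
7 | 4-(benzyloxy)benzyl bromide | BrCc1ccc(OCc2ccccc2)cc1 | starting material
8 | lithium enolate of 6 | COc1ccc(C[C@@H]2COC(O[Li])=C2)cc1 | intermediate (not isolated)
9 | (3S,4S)-3-[4-(benzyloxy)benzyl]-4-(4-methoxybenzyl)dihydrofuran-2(3H)-one (trans) | COc1ccc(C[C@@H]2COC(=O)[C@H]2Cc2ccc(OCc3ccccc3)cc2)cc1 | intermediate
10 | (2S,3S)-2-[4-(benzyloxy)benzyl]-3-(4-methoxybenzyl)butane-1,4-diol | COc1ccc(C[C@H](CO)[C@@H](CO)Cc2ccc(OCc3ccccc3)cc2)cc1 | intermediate
11 | (2S,3S)-2-[4-(benzyloxy)benzyl]-3-(4-methoxybenzyl)butanedial | COc1ccc(C[C@H](C=O)[C@@H](C=O)Cc2ccc(OCc3ccccc3)cc2)cc1 | intermediate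
12 | phloroglucinol | Oc1cc(O)cc(O)c1 | starting material
13 | 1,3,5-tris(methoxymethoxy)benzene | COCOc1cc(OCOC)cc(OCOC)c1 | intermediate
14 | 2,4,6-tris(methoxymethoxy)phenyllithium | [Li]c1c(OCOC)cc(OCOC)cc1OCOC | intermediate (not isolated)
15 | (2S,3S)-2-[4-(benzyloxy)benzyl]-3-(4-methoxybenzyl)-1,4-bis[2,4,6-tris(methoxymethoxy)phenyl]butane-1,4-diol, carbinol epimers | COc1ccc(C[C@H](C(O)c2c(OCOC)cc(OCOC)cc2OCOC)[C@@H](C(O)c2c(OCOC)cc(OCOC)cc2OCOC)Cc2ccc(OCc3ccccc3)cc2)cc1 | intermediate
16 | (2S,3S)-2-[4-(benzyloxy)benzyl]-3-(4-methoxybenzyl)-1,4-bis[2,4,6-tris(methoxymethoxy)phenyl]butane-1,4-dione | COc1ccc(C[C@H](C(=O)c2c(OCOC)cc(OCOC)cc2OCOC)[C@@H](C(=O)c2c(OCOC)cc(OCOC)cc2OCOC)Cc2ccc(OCc3ccccc3)cc2)cc1 | intermediate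
17 | (2S,3S)-2-[4-(benzyloxy)benzyl]-1,4-bis[2-hydroxy-4,6-bis(methoxymethoxy)phenyl]-3-(4-methoxybenzyl)butane-1,4-dione | COc1ccc(C[C@H](C(=O)c2c(O)cc(OCOC)cc2OCOC)[C@@H](C(=O)c2c(O)cc(OCOC)cc2OCOC)Cc2ccc(OCc3ccccc3)cc2)cc1 | intermediate
18 | (2S,3S)-2-(4-hydroxybenzyl)-1,4-bis[2-hydroxy-4,6-bis(methoxymethoxy)phenyl]-3-(4-methoxybenzyl)butane-1,4-dione (precursor of the key step) | COc1ccc(C[C@H](C(=O)c2c(O)cc(OCOC)cc2OCOC)[C@H](Cc2ccc(O)cc2)C(=O)c2c(O)cc(OCOC)cc2OCOC)cc1 | intermediate
19 | (2S,3R)-3-{(2S)-1-[2-hydroxy-4,6-bis(methoxymethoxy)phenyl]-3-(4-methoxyphenyl)-1-oxopropan-2-yl}-2-(4-hydroxyphenyl)-5,7-bis(methoxymethoxy)chroman-4-one (ring C'' closed, ring C still open) | COc1ccc(C[C@H](C(=O)c2c(O)cc(OCOC)cc2OCOC)[C@H]2C(=O)c3c(OCOC)cc(OCOC)cc3O[C@@H]2c2ccc(O)cc2)cc1 | intermediate (not isolated)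
20 | (2S,3R,2''S,3''R)-2''-(4-hydroxyphenyl)-2-(4-methoxyphenyl)-5,7,5'',7''-tetrakis(methoxymethoxy)-3,3''-biflavanone (product of the key step) | COc1ccc([C@H]2Oc3cc(OCOC)cc(OCOC)c3C(=O)[C@@H]2[C@H]2C(=O)c3c(OCOC)cc(OCOC)cc3O[C@@H]2c2ccc(O)cc2)cc1 | intermediate
21 | (2S,3R,2''S,3''R)-5,7,5'',7''-tetrahydroxy-2''-(4-hydroxyphenyl)-2-(4-methoxyphenyl)-3,3''-biflavanone | COc1ccc([C@H]2Oc3cc(O)cc(O)c3C(=O)[C@@H]2[C@H]2C(=O)c3c(O)cc(O)cc3O[C@@H]2c2ccc(O)cc2)cc1 | target

Total step count: 13.
Longest linear sequence: 12 steps (steps 1–6 and 8–13; step 7 is a one-step side branch).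

Steps most likely to fail

Step 12 (new method). The C3 or C3'' configuration may be lost if a methide or cation tautomerises to a chalcone before the phenol closes. The C2 cation may also be captured by the remote ketone oxygen in a five-membered mode, and the first-formed hydroxyphenyl flavanone half may be overoxidised toward a flavone while the slower methoxybenzyl site reacts. Fallback with known chemistry, setting out from 16: the two 4-alkoxybenzylic CH2 groups would first be acetoxylated intermolecularly (DDQ, AcOH/CH2Cl2, rt, the known benzylic acetoxylation of 4-alkoxy-alkylbenzenes) to the bis(benzylic acetate) F1, so that no free phenol meets the oxidant. HCl in MeOH would then remove the six MOM groups and ionise the benzylic acetates, and each ring would close by acid-mediated SN1 capture of an ortho-hydroxyl under thermodynamic 2,3-trans control, giving the 4'''-O-benzyl ether of the target F2. Hydrogenolysis (H2, 10% Pd/C, EtOAc) returns to the route at 21.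

Step 8. After the first addition the alkoxide may close onto the second formyl group as a lactolate and stall the second addition. The basic, hindered aryllithium may also enolise the dialdehyde and epimerise it, a risk already present when the dialdehyde is formed in step 6. Fallback, setting out from lactone 9 and avoiding the dialdehyde: DIBAL-H (toluene, −78 °C) would give the lactol F3. Aryllithium 14 (3 equiv, the first deprotonating the lactol) would open it to the 1,4-diol F4. Dess–Martin oxidation of both hydroxyls would give the keto aldehyde F5, a second addition of 14 at −78 °C the hydroxy ketone F6, and a final Dess–Martin oxidation returns to the route at 16.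

Step 10. The cleavage may not stop at one ortho acetal per ring, either removing the second ortho or the para MOM groups or stalling after one ring. Fallback, setting out from 16, replaces selectivity in cleavage by selectivity in protection: all six MOM groups would be removed (HCl, MeOH, rt, kept short and cool so that the 1,4-diketone does not cyclise to a furan) to give the hexaphenol F7. MOMCl (4.2 equiv) and i-Pr2NEt in CH2Cl2 at 0 °C would then protect the four non-chelated hydroxyls and leave the hydrogen-bonded ortho-hydroxyl of each ring free, returning to the route at 17.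

Further compounds
F1 | step 12 | bis(benzylic acetate) of 16: both ArCH2 groups converted to ArCH(OAc), backbone configuration of 16 retained, acetoxy centres as a mixture | COc1ccc(C(OC(C)=O)[C@H](C(=O)c2c(OCOC)cc(OCOC)cc2OCOC)[C@@H](C(=O)c2c(OCOC)cc(OCOC)cc2OCOC)C(OC(C)=O)c2ccc(OCc3ccccc3)cc2)cc1
F2 | step 12 | (2S,3R,2''S,3''R)-2''-[4-(benzyloxy)phenyl]-5,7,5'',7''-tetrahydroxy-2-(4-methoxyphenyl)-3,3''-biflavanone | COc1ccc([C@H]2Oc3cc(O)cc(O)c3C(=O)[C@@H]2[C@H]2C(=O)c3c(O)cc(O)cc3O[C@@H]2c2ccc(OCc3ccccc3)cc2)cc1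
F3 | step 8 | (3S,4S)-3-[4-(benzyloxy)benzyl]-4-(4-methoxybenzyl)tetrahydrofuran-2-ol (anomers) | COc1ccc(C[C@@H]2COC(O)[C@H]2Cc2ccc(OCc3ccccc3)cc2)cc1
F4 | step 8 | (2S,3S)-2-[4-(benzyloxy)benzyl]-3-(4-methoxybenzyl)-1-[2,4,6-tris(methoxymethoxy)phenyl]butane-1,4-diol (carbinol epimers) | COc1ccc(C[C@H](CO)[C@@H](C(O)c2c(OCOC)cc(OCOC)cc2OCOC)Cc2ccc(OCc3ccccc3)cc2)cc1
F5 | step 8 | (2S,3S)-3-[4-(benzyloxy)benzyl]-2-(4-methoxybenzyl)-4-oxo-4-[2,4,6-tris(methoxymethoxy)phenyl]butanal | COc1ccc(C[C@H](C=O)[C@@H](C(=O)c2c(OCOC)cc(OCOC)cc2OCOC)Cc2ccc(OCc3ccccc3)cc2)cc1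
F6 | step 8 | (2S,3S)-2-[4-(benzyloxy)benzyl]-4-hydroxy-3-(4-methoxybenzyl)-1,4-bis[2,4,6-tris(methoxymethoxy)phenyl]butan-1-one (carbinol epimers) | COc1ccc(C[C@H](C(O)c2c(OCOC)cc(OCOC)cc2OCOC)[C@@H](C(=O)c2c(OCOC)cc(OCOC)cc2OCOC)Cc2ccc(OCc3ccccc3)cc2)cc1
F7 | step 10 | (2S,3S)-2-[4-(benzyloxy)benzyl]-3-(4-methoxybenzyl)-1,4-bis(2,4,6-trihydroxyphenyl)butane-1,4-dione | COc1ccc(C[C@H](C(=O)c2c(O)cc(O)cc2O)[C@@H](C(=O)c2c(O)cc(O)cc2O)Cc2ccc(OCc3ccccc3)cc2)cc1
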